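The runs come from a simulation on assumed constants, and the scatter is random.

In these runs the solid substrate left over keeps feeding the solution, so the first thing to reckon is how fast it does so.

| flask | solid substrate | coupling partner | remark | time |
|---|---|---|---|---|
| Tuesday's | 0.039 M | 0.082 M | run made earlier |  |
| Wednesday's | 0.039 M | 0.13 M | run made earlier |  |
| Saturday's | 0.078 M | 0.0585 M | run made earlier |  |
| flask | 0.039 M | 0.0585 M |  | 5.0 min |

| run | time / min | target / % | dissolved substrate / % |
|---|---|---|---|
| Tuesday's | 0.250 | 3.2 | 0.7 |
| Tuesday's | 0.833 | 11.6 | 0.4 |
| Tuesday's | 1.33 | 17.4 | 0.7 |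
| Tuesday's | 2.00 | 24.3 | 0.8 |
| Tuesday's | 3.00 | 33.4 | 0.4 |
| Wednesday's | 0.250 | 4.0 | 0.2 |
| Wednesday's | 0.833 | 11.6 | 0.3 |
| Wednesday's | 1.33 | 17.3 | 0 |
| Wednesday's | 2.00 | 24.5 | 0.2 |
| Wednesday's | 3.00 | 34.6 | 0.4 |
| Saturday's | 0.667 | 4.2 | 0.4 |
| Saturday's | 1.33 | 8.2 | 0.2 |
| Saturday's | 2.00 | 11.6 | 0.9 |
| Saturday's | 2.50 | 14.7 | 0.6 |
| Saturday's | 3.00 | 16.8 | 0.4 |

(scatter of a reading: 0.3 percentage points)

- percent here means solid substrate units held: one side product counts as two
- solid substrate is a solid; its amount is given per volume of the solution
- the numbers in the tables scatter with a standard deviation of 0.3 percentage points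
- steps that have been proposed: target <-> isomer of the product; coupling partner <-> dormant form; solid substrate <-> dissolved substrate; 2 dissolved substrate -> side product; dissolved substrate + coupling partner -> target
- at the start none of the solid substrate is in solution
- dissolved substrate means what is dissolved; the solid is not counted in it

1. the target standing at 5.0 min, as a percentage of the solid substrate charged
2. concentration of dissolved substrate in solution at 5.0 min, in percent of saturation

Tuesday's run holds 11.6% target at 0.833 min on a charge of 0.039 M, which gives 0.00543 M min⁻¹: this is the feed, the molar amount of target formed per minute while a run is young. Wednesday's run, with more coupling partner, reads the same 11.6%, and Saturday's, with twice the solid and less coupling partner, reads 0.00491 M min⁻¹. So dissolving looks like the rate-limiting step.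

One chemist freezes the feed for the whole run and expects target to follow it, reaching 69.6% of the charge by 5.0 min. Tuesday's last reading stands against that view, 33.4% against a line of 41.8%, a gap of 8.4 percentage points that is far beyond the scatter. The second chemist, who made the forecast, also takes a steady feed but lets target turn into isomer: "The apparent slowing tracks target concentration, not solid left". Her forecast is 50% target and 4% of saturation.

The flask gives 46.9% target and 3.36% of saturation, so the forecast stands. Isomer of the product holds 25.1% at 5.00 min. Target and isomer together make 72.0%, close to the 69.6% from the feed. The straight line came close early: at 0.500 min it gives 6.96%, and the flask has 6.37% target, that time being shorter than the 2.51 min relaxation half-life of target and isomer.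

    target ⇌ isomer of the product (K = 3.20, k = 0.210 min⁻¹)
    coupling partner ⇌ dormant form (K = 0.330, k = 0.0110 min⁻¹)
    solid substrate ⇌ dissolved substrate, rate k3*(cs3 - [dissolved substrate]) while solid is left; crystals form when [dissolved substrate] > cs3 (solubility = 17.0 mM, k = 0.350 min⁻¹)
    2 dissolved substrate → side product (k = 250 L mol⁻¹ min⁻¹)
    dissolved substrate + coupling partner → target (k = 340 L mol⁻¹ min⁻¹)

With 0.035 M of coupling partner the feed holds no term for the partner, so it again predicts 30.4% of the solid left at 5.00 min. That neighbour flask computes to 27.3% solid and 41.6% target.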